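# Proposed total synthesis of CNP0187917.1 by ring-closing metathesis at C4=C5

## The problem

CNP0187917.1 is a germacranolide (germacrane numbering C1–C15 is used for every compound below). A ten-membered carbocycle C1–C10 is trans-fused along C6–C7 to an α-methylene-γ-butyrolactone (O6–C12, C11=C13). It carries a trans 1,10-epoxide, one ring alkene (Z-C4=C5, trisubstituted, bearing C15H2OH), a free 3-hydroxyl and an 8-angelate. The SMILES reads as 1R,3S,6R,7R,8R,10R.

The three contiguous centres C6, C7 and C8 can be relayed from one another. A substituent at C6 on a butenolide directs a new bond at C7 to the opposite face (trans lactone), and a chair transition state passes this on to C8. That relay, however, gives the 7,8-relationship opposite to the one in the target (the 8-oxygen must be cis to C11), so C8 needs one inversion. C3 and the epoxide carbons C1/C10 are separated from this triad and from each other by methylene groups, so they must be set by reagent control.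

The α-methylene lactone is a Michael acceptor and is base-sensitive, the angelate isomerises readily to the tiglate, and the trisubstituted epoxide does not tolerate strong acid, least of all with a free 3-hydroxyl or a transannular alkene nearby. The ten-membered ring is strained and slow to close, so the closure should be neutral and leave almost nothing to be done after it.

The feature that allows this is C4=C5: it is the only C=C inside the ring and lies between the oxygenated carbons C3/C15 and the lactone carbon C6. It can be cut into a vinyl group on the finished lactone and the exocyclic methylene of a 1,3-dioxane that ties O3 and O15 together. One correction to this idea is needed. If C1=C10 were still an alkene during ring closure it would sit in a 1,7-relationship to the C6 vinyl group, and the C5 alkylidene would close a cyclohexene (C5=C10) with loss of the C1–C4 arm. The epoxide is therefore installed before the ring is closed.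

## Retrosynthesis

**28 ⇒ 27 (O–C bonds of the acetonide only).** The target 28 is taken back to its 3,15-acetonide 27, so that the only operation after ring closure is a mild transketalisation. The alternative, epoxidising C1=C10 after ring closure, would leave that alkene in the metathesis substrate, where cyclohexene formation is expected to outrun closure of the ten-membered ring. It would also leave the facial selectivity of the epoxidation to the conformation of the macrocycle. The forward step must remove the acetonide without opening the epoxide.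

**27 ⇒ 26 (C4=C5; key step).** Cutting the ring alkene gives the open-chain tetraene 26: the C6 vinyl lactone bearing the 8-angelate and the 1,10-epoxide, with a 5-methylene-1,3-dioxane at the far end. Against the neighbouring cuts, C7–C8 would need a macrocyclic allylation with two new stereocentres formed in the ring-closing event, and C9–C10 or C1–C10 would bring the epoxide stereochemistry into the closure. The C4=C5 cut forms no stereocentre, and all six are already in 26. The forward reaction must engage a monosubstituted and a 1,1-disubstituted alkene, leave two electron-poor alkenes alone, and give the Z alkene.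

**26 ⇒ 24 + 25 (C8–O).** The ester is cut to alcohol 24 and angelic acid 25 with inversion at C8. This is chosen because the reliable way of making the C7–C8 bond (next paragraph) gives the 8-epimer. A Mitsunobu esterification corrects the centre and introduces the acyl group in one neutral step, before the ring makes C8 more hindered.

**24 ⇒ 22 + 8 (C7–C8).** Alcohol 24 is cut between C7 and C8 into the β,γ-epoxy aldehyde 22 and the bromobutenolide 8. The fragments are of similar size, and the cyclic allyl donor fixes its own geometry, so the C6 vinyl group dictates the face at C7 and the chair transition state dictates C8. The neighbouring option is to form C6–C7 by adding an open-chain allylmetal that already carries C8 to acrolein 2. It was set aside because its facial selectivity would rest on a freely rotating allylic stereocentre and cannot be predicted with confidence. The forward reaction must be mild enough for an epoxy aldehyde.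

**22 ⇒ 21 ⇒ 20 ⇒ 19 (C8 oxidation level; C1–O and C10–O).** The aldehyde comes from the silyl ether 20 by desilylation to 21 and oxidation. The epoxide of 20 comes from the E-trisubstituted alkene of 19 by a catalyst-controlled epoxidation. At this stage the only other alkene is the electron-poor dioxane methylene, and the molecule has no base-sensitive group.

**19 ⇒ 18 ⇒ 15 + 12 (C4=CH2; C2–C3).** The exocyclic methylene is taken back to ketone 18. Ketone 18 is the α-alkylation product of dihydroxyacetone acetonide 13, via its SAMP hydrazone 15 (from 13 and 14), with the allylic bromide 12. This one bond sets C3 by auxiliary control and delivers the diol already tied into the dioxane that the key step needs.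

**12 ⇒ 11 ⇒ 9 (C1–C2 and C10–C14).** The E-trisubstituted alkene of bromide 12 is traced through allylic alcohol 11 to the silyl ether 9 of but-3-yn-1-ol: methylalumination of the alkyne and capture with formaldehyde form both C–C bonds with defined geometry.

**8 ⇒ 7 ⇒ 6 ⇒ 4 ⇒ 1 + 2 (lactone fragment).** The allylic bromide of 8 comes from silyl ether 7. The butenolide ring of 7 (C12–O6 and C11–C12) comes from carbonylation of the Z-iodoalkenol 6. The iodoalkene comes from the propargylic alcohol 4 by hydroxyl-directed hydroalumination, and 4 comes from an enantioselective addition of alkyne 1 to acrolein 2. C6 is thus set once, by a catalyst, and is carried unchanged into the target.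

## Roads not taken

**Alternative 1:** The cut is an extra C6–C10 bond: the ten-membered ring would be released from the hydroazulene diol monomesylate A1 by a Wharton–Grob fragmentation. In the forward step KOtBu turns the C6 hydroxyl into an alkoxide, which expels the antiperiplanar C1 mesylate, giving the C6 ketone and E-C1=C10 of dienone A2.

- Merits: the ring is opened out of a bicycle rather than closed, so dilution, catalyst lifetime and alkene chemoselectivity do not matter, and the E geometry follows stereospecifically from the C1/C10 relationship. In reliability of ring formation this road is better than the chosen one.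
- Weak points: A2 has no lactone carbons and C7 is still a methylene group. After the fragmentation one would have to alkylate C7 in a flexible ring next to a β-alkoxy ketone (prone to elimination under the basic conditions), reduce C6 selectively, exchange the C8 ether for the angelate and epoxidise C1=C10 under substrate control. A1 itself needs five stereocentres.
- Comparison: the chosen plan accepts a less certain ring closure but has the lactone, the ester and all six stereocentres in place before it, with one deprotection after it.

**Alternative 2:** The cut is O6–C12 and C11–C12: the methylene lactone would be built last on the macrocyclic homopropargylic alcohol A3. In the forward step divalent palladium (PdCl2(PPh3)2, SnCl2, CO) carbonylates the C6 hydroxyl and adds the acyl group across the C7 ethynyl group to give A4.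

- Merits: the Michael acceptor is never exposed to phosphines, fluoride or a ruthenium alkylidene, and the trans fusion follows from C6/C7. In protecting the most sensitive group this road is better.
- Weak points: it does not solve the ten-membered ring. A3 already contains the ring, both alkenes and the C6–C8 triad, so the hard part is only moved. The acidic palladium/tin conditions would also meet an allylic alcohol at C6, two allylic silyl ethers and the angelate.
- Comparison: the chosen plan forms the lactone early under aqueous zinc conditions, and uses the lactone's C6 centre to set C7, which Alternative 2 would have to set otherwise. Against this it must carry the methylene lactone through a Mitsunobu reaction and a metathesis, both neutral.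

**Alternative 3:** The cut is C9–C10: the ring would be closed from the bromomethyl ketone A5 by a samarium Reformatsky reaction. In the forward step SmI2 (divalent samarium) turns the C9 bromide into the samarium enolate of the C8 ketone, which adds to the C10 methyl ketone to give the hydroxy ketone A6.

- Merits: samarium-templated closures of medium rings are among the most dependable, and the step forms the oxygenated quaternary C10, from which the epoxide could be closed by displacement at C1. As a ring-forming event it is probably more reliable than the metathesis.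
- Weak points: C10 is set by a chelate in a forming macrocycle. A6 still needs reduction at C8 with the right sense, acylation, activation of C1 and epoxide closure, and α-methylenation of the lactone. The C8 ketone has the lactone oxygen in the β-position, so elimination is a risk.
- Comparison: the chosen plan sets C1/C10 by a catalyst before ring closure and needs one step after it, against five or more here.

Key step: step 15

## Route

Remark on the chemistry: the (S,S)-ProPhenol ligand in step 1 is assumed to deliver the alkynyl group to the Si face of acrolein; if the sense is the opposite, its antipode is used.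

Step 1
Reactants: 1 tert-butyldimethyl(prop-2-yn-1-yloxy)silane; 2 acrolein
Product: 4 (3R)-6-[(tert-butyldimethylsilyl)oxy]hex-1-en-4-yn-3-ol, via methylzinc acetylide 3 (not isolated)
Conditions: Me2Zn, (S,S)-ProPhenol (10 mol%), Ph3PO (20 mol%), toluene, 0 °C; then 2
Reagents that add atoms: none
Why: Zinc–ProPhenol-catalysed asymmetric alkynylation of an enal: the alkynylzinc formed from 1 and Me2Zn adds 1,2 to acrolein inside the dinuclear zinc pocket, and Si-face delivery sets C6 as R.

Step 2
Reactants: 4 (3R)-6-[(tert-butyldimethylsilyl)oxy]hex-1-en-4-yn-3-ol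
Product: 6 (3R,4Z)-6-[(tert-butyldimethylsilyl)oxy]-5-iodohexa-1,4-dien-3-ol, via cyclic alkenylalanate 5 (not isolated)
Conditions: NaAlH2(OCH2CH2OCH3)2, THF, 0 °C; then I2, −78 °C
Reagents that add atoms: iodine, II
Why: Hydroxyl-directed trans-hydroalumination of a propargylic alcohol followed by iodinolysis: hydride goes to C7 and aluminium to C11 within a five-membered alanate, so iodine ends cis to the carbinol carbon (Z) and the vinyl group and C6 are untouched.

Step 3
Reactants: 6 (3R,4Z)-6-[(tert-butyldimethylsilyl)oxy]-5-iodohexa-1,4-dien-3-ol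
Product: 7 (5R)-3-{[(tert-butyldimethylsilyl)oxy]methyl}-5-ethenylfuran-2(5H)-one
Conditions: PdCl2(PPh3)2 (5 mol%), CO (1 atm), K2CO3, THF, 25 °C
Reagents that add atoms: carbon monoxide, [C-]#[O+]
Why: Palladium-catalysed carbonylative lactonisation of a (Z)-3-iodoallylic alcohol: zerovalent palladium inserts into the C–I bond, CO inserts, and the cis hydroxyl captures the acylpalladium to close the butenolide; no bond to C6 is broken and the weak heterogeneous base limits epimerisation at the γ-carbon.

Step 4
Reactants: 7 (5R)-3-{[(tert-butyldimethylsilyl)oxy]methyl}-5-ethenylfuran-2(5H)-one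
Product: 8 (5R)-3-(bromomethyl)-5-ethenylfuran-2(5H)-one
Conditions: Ph3PBr2, CH2Cl2, 0 °C → rt
Reagents that add atoms: dibromotriphenylphosphorane Ph3PBr2, BrP(Br)(c1ccccc1)(c1ccccc1)c1ccccc1
Why: Direct conversion of a primary allylic silyl ether into the bromide with Ph3PBr2; it avoids fluoride or amine base, which could racemise the butenolide through its dienolate, and the conjugated bromomethyl isomer is the stable one.

Step 5
Reactants: 9 (but-3-yn-1-yloxy)(tert-butyl)dimethylsilane
Product: 11 (2E)-5-[(tert-butyldimethylsilyl)oxy]-3-methylpent-2-en-1-ol, via alkenyldimethylalane 10 (not isolated)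
Conditions: AlMe3, Cp2ZrCl2 (25 mol%), CH2Cl2, 0 °C → rt; then n-BuLi, (CH2O)n, THF, −78 °C → rt
Reagents that add atoms: trimethylaluminium, C[Al](C)C; formaldehyde (from paraformaldehyde), C=O
Why: Negishi zirconium-catalysed carboalumination: syn addition of Me–Al puts the methyl group on C10 and aluminium on C1, and the derived alanate is hydroxymethylated with retention, so the E alkene (C2 trans to C9) results.

Step 6
Reactants: 11 (2E)-5-[(tert-butyldimethylsilyl)oxy]-3-methylpent-2-en-1-ol
Product: 12 {[(3E)-5-bromo-3-methylpent-3-en-1-yl]oxy}(tert-butyl)dimethylsilane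
Conditions: CBr4, PPh3, CH2Cl2, 0 °C
Reagents that add atoms: tetrabromomethane, BrC(Br)(Br)Br
Why: Appel bromination of a primary allylic alcohol; SN2 displacement of the alkoxyphosphonium ion gives the unrearranged bromide with the alkene geometry kept.

Step 7
Reactants: 13 2,2-dimethyl-1,3-dioxan-5-one; 14 (S)-1-amino-2-(methoxymethyl)pyrrolidine (SAMP)
Product: 15 (2S)-N-(2,2-dimethyl-1,3-dioxan-5-ylidene)-2-(methoxymethyl)pyrrolidin-1-amine
Conditions: cyclohexane, 4 Å molecular sieves, 60 °C
Reagents that add atoms: none
Why: Condensation of a ketone with a hydrazine to the SAMP hydrazone; the symmetric ketone gives a single product.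

Step 8
Reactants: 15 (2S)-N-(2,2-dimethyl-1,3-dioxan-5-ylidene)-2-(methoxymethyl)pyrrolidin-1-amine; 12 {[(3E)-5-bromo-3-methylpent-3-en-1-yl]oxy}(tert-butyl)dimethylsilane
Product: 18 (4S)-4-{(2E)-5-[(tert-butyldimethylsilyl)oxy]-3-methylpent-2-en-1-yl}-2,2-dimethyl-1,3-dioxan-5-one, via lithium azaenolate 16 (not isolated), via alkylated hydrazone 17 (not isolated)
Conditions: t-BuLi, THF, −78 °C; 12, −100 → −78 °C; then saturated aqueous (CO2H)2, Et2O, rt
Reagents that add atoms: water, O
Why: Enders SAMP-hydrazone α-alkylation: the lithium azaenolate, held by chelation to the methoxymethyl group, is alkylated by the allylic bromide (SN2) on its open face, which with SAMP sets C3 as S; two-phase oxalic acid then cleaves the hydrazone without epimerisation or loss of the acetonide and returns the auxiliary.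

Step 9
Reactants: 18 (4S)-4-{(2E)-5-[(tert-butyldimethylsilyl)oxy]-3-methylpent-2-en-1-yl}-2,2-dimethyl-1,3-dioxan-5-one
Product: 19 tert-butyl{[(3E)-5-[(4S)-2,2-dimethyl-5-methylidene-1,3-dioxan-4-yl]-3-methylpent-3-en-1-yl]oxy}dimethylsilane
Conditions: Cp2TiMe2, toluene, 65 °C, dark
Reagents that add atoms: dimethyltitanocene Cp2TiMe2, C[Ti](C)(C1C=CC=C1)C1C=CC=C1
Why: Petasis methylenation: the titanium methylidene formed on heating converts the ketone into the exocyclic alkene under non-basic conditions, so the adjacent C3 centre is not epimerised.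

Step 10
Reactants: 19 tert-butyl{[(3E)-5-[(4S)-2,2-dimethyl-5-methylidene-1,3-dioxan-4-yl]-3-methylpent-3-en-1-yl]oxy}dimethylsilane
Product: 20 tert-butyl(2-{(2R,3R)-3-[((4S)-2,2-dimethyl-5-methylidene-1,3-dioxan-4-yl)methyl]-2-methyloxiran-2-yl}ethoxy)dimethylsilane
Conditions: 1,2:4,5-di-O-isopropylidene-β-D-erythro-2,3-hexodiulo-2,6-pyranose (30 mol%), KHSO5 (as 2KHSO5·KHSO4·K2SO4), K2CO3, Bu4NHSO4, Na2B4O7 buffer, MeCN/CH2(OMe)2/H2O, 0 °C
Reagents that add atoms: potassium peroxymonosulfate KHSO5, [K+].[O-]S(=O)(=O)OO
Why: Shi asymmetric epoxidation: the dioxirane of the D-fructose-derived ketone transfers oxygen to the electron-rich E-trisubstituted C1=C10 alkene through the spiro transition state, which for this olefin class gives the (R,R)-epoxide (1R,10R); the 1,1-disubstituted alkene with two allylic oxygens is much less reactive.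

Step 11
Reactants: 20 tert-butyl(2-{(2R,3R)-3-[((4S)-2,2-dimethyl-5-methylidene-1,3-dioxan-4-yl)methyl]-2-methyloxiran-2-yl}ethoxy)dimethylsilane
Product: 21 2-{(2R,3R)-3-[((4S)-2,2-dimethyl-5-methylidene-1,3-dioxan-4-yl)methyl]-2-methyloxiran-2-yl}ethan-1-ol
Conditions: Bu4NF, THF, 0 °C
Reagents that add atoms: none
Why: Fluoride-induced cleavage of a primary silyl ether; the epoxide and the acetonide are stable to fluoride and to the mildly basic medium.

Step 12
Reactants: 21 2-{(2R,3R)-3-[((4S)-2,2-dimethyl-5-methylidene-1,3-dioxan-4-yl)methyl]-2-methyloxiran-2-yl}ethan-1-ol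
Product: 22 2-{(2R,3R)-3-[((4S)-2,2-dimethyl-5-methylidene-1,3-dioxan-4-yl)methyl]-2-methyloxiran-2-yl}acetaldehyde
Conditions: Dess–Martin periodinane, NaHCO3, CH2Cl2, 0 °C → rt
Reagents that add atoms: none
Why: Dess–Martin oxidation of a primary alcohol under buffered, near-neutral conditions, which should give the β,γ-epoxy aldehyde without β-elimination; it is used at once without chromatography.

Step 13
Reactants: 22 2-{(2R,3R)-3-[((4S)-2,2-dimethyl-5-methylidene-1,3-dioxan-4-yl)methyl]-2-methyloxiran-2-yl}acetaldehyde; 8 (5R)-3-(bromomethyl)-5-ethenylfuran-2(5H)-one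
Product: 24 (4R,5R)-4-[(1S)-2-{(2R,3R)-3-[((4S)-2,2-dimethyl-5-methylidene-1,3-dioxan-4-yl)methyl]-2-methyloxiran-2-yl}-1-hydroxyethyl]-5-ethenyl-3-methylideneoxolan-2-one, via allylzinc bromide 23 (not isolated)
Conditions: Zn dust, THF/saturated aqueous NH4Cl, 0 °C → rt
Reagents that add atoms: none
Why: Zinc Barbier allylation with a 3-(bromomethyl)butenolide: the allylzinc reacts through C7 in a chair transition state, anti to the vinyl group on C6 (trans lactone, 7R) and with the aldehyde chain equatorial, which gives the anti adduct with C8 as S, the epimer that the next step inverts; the ring fixes the allyl geometry, so both new centres follow from C6.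

Step 14
Reactants: 24 (4R,5R)-4-[(1S)-2-{(2R,3R)-3-[((4S)-2,2-dimethyl-5-methylidene-1,3-dioxan-4-yl)methyl]-2-methyloxiran-2-yl}-1-hydroxyethyl]-5-ethenyl-3-methylideneoxolan-2-one; 25 angelic acid
Product: 26 (1R)-2-{(2R,3R)-3-[((4S)-2,2-dimethyl-5-methylidene-1,3-dioxan-4-yl)methyl]-2-methyloxiran-2-yl}-1-[(2R,3R)-2-ethenyl-4-methylidene-5-oxooxolan-3-yl]ethyl (2Z)-2-methylbut-2-enoate
Conditions: PPh3, diisopropyl azodicarboxylate, toluene, 0 °C → rt
Reagents that add atoms: none
Why: Mitsunobu esterification: SN2 displacement of the alkoxyphosphonium ion by angelate inverts C8 to R and installs the ester in one neutral step, which keeps the Z geometry of the acid and spares the methylene lactone and the epoxide.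

Step 15
Reactants: 26 (1R)-2-{(2R,3R)-3-[((4S)-2,2-dimethyl-5-methylidene-1,3-dioxan-4-yl)methyl]-2-methyloxiran-2-yl}-1-[(2R,3R)-2-ethenyl-4-methylidene-5-oxooxolan-3-yl]ethyl (2Z)-2-methylbut-2-enoate
Product: 27 (1R,3S,4Z,6R,7R,8R,10R)-8-angeloyloxy-1,10-epoxy-3,15-(isopropylidenedioxy)germacra-4,11(13)-dien-12,6-olide
Conditions: RuCl2(H2IMes)(PCy3)(=CHPh) (second-generation Grubbs catalyst, 20 mol% in portions), toluene, 0.5 mM, 80 °C, argon sparge
Reagents that add atoms: none
Why: The ruthenium benzylidene exchanges onto the monosubstituted C6 vinyl group to give the C5 alkylidene, which adds across the 1,1-disubstituted C4 methylene of the dioxane; the metallacyclobutane opens to C4=C5 and a ruthenium methylidene, and ethene is lost. The closest known reaction type is ring-closing metathesis with this catalyst to trisubstituted alkenes in lactone-fused medium rings. One ring is closed, the ten-membered carbocycle, by macrocyclic ring-closing metathesis between a terminal vinyl group and an exocyclic methylene group with the new alkene inside the ring. No stereocentre is formed; the Z geometry is expected because an E alkene cannot span the trans-lactone-fused ten-membered ring without severe strain. The step needs chemoselectivity among four alkenes and against oligomerisation: only the vinyl group is monosubstituted, so the catalyst loads there; the α-methylene lactone and the angelate are electron-poor (the latter also trisubstituted) and poor partners. The dioxane holds O3 and O15 back from the methylene group, and the trans lactone brings the two ends together. Because C1/C10 is already an epoxide, the alkylidene has no 1,7-alkene with which to close a cyclohexene. High dilution and removal of ethene favour the intramolecular path.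

Step 16
Reactants: 27 (1R,3S,4Z,6R,7R,8R,10R)-8-angeloyloxy-1,10-epoxy-3,15-(isopropylidenedioxy)germacra-4,11(13)-dien-12,6-olide
Product: 28 (1R,3S,4Z,6R,7R,8R,10R)-8-angeloyloxy-1,10-epoxy-3,15-dihydroxygermacra-4,11(13)-dien-12,6-olide (CNP0187917.1)
Conditions: pyridinium p-toluenesulfonate, MeOH, 0 °C → rt
Reagents that add atoms: none
Why: Acid-catalysed transketalisation of a 1,3-diol acetonide to methanol; the weak pyridinium acid in cold anhydrous methanol is chosen so that the acetonide exchanges while the trisubstituted epoxide, the lactone and the angelate are left alone.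

## Compound list

1 | tert-butyldimethyl(prop-2-yn-1-yloxy)silane | C#CCO[Si](C)(C)C(C)(C)C | starting material
2 | acrolein | C=CC=O | starting material
3 | methyl{3-[(tert-butyldimethylsilyl)oxy]prop-1-yn-1-yl}zinc | C[Zn]C#CCO[Si](C)(C)C(C)(C)C | intermediate
4 | (3R)-6-[(tert-butyldimethylsilyl)oxy]hex-1-en-4-yn-3-ol | C=C[C@@H](O)C#CCO[Si](C)(C)C(C)(C)C | intermediate
5 | sodium cyclic alkenylalanate of 4 (O6–Al–C11 five-membered ring, two 2-methoxyethoxy groups on Al) | [Na+].COCCO[Al-]1(OCCOC)O[C@H](C=C)C=C1CO[Si](C)(C)C(C)(C)C | intermediate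
6 | (3R,4Z)-6-[(tert-butyldimethylsilyl)oxy]-5-iodohexa-1,4-dien-3-ol | C=C[C@@H](O)/C=C(\I)CO[Si](C)(C)C(C)(C)C | intermediate
7 | (5R)-3-{[(tert-butyldimethylsilyl)oxy]methyl}-5-ethenylfuran-2(5H)-one | O=C1O[C@H](C=C)C=C1CO[Si](C)(C)C(C)(C)C | intermediate
8 | (5R)-3-(bromomethyl)-5-ethenylfuran-2(5H)-one | O=C1O[C@H](C=C)C=C1CBr | intermediate
9 | (but-3-yn-1-yloxy)(tert-butyl)dimethylsilane | C#CCCO[Si](C)(C)C(C)(C)C | starting material
10 | {(1E)-4-[(tert-butyldimethylsilyl)oxy]-2-methylbut-1-en-1-yl}dimethylalane | C[Al](C)/C=C(\C)CCO[Si](C)(C)C(C)(C)C | intermediate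
11 | (2E)-5-[(tert-butyldimethylsilyl)oxy]-3-methylpent-2-en-1-ol | OC/C=C(\C)CCO[Si](C)(C)C(C)(C)C | intermediate
12 | {[(3E)-5-bromo-3-methylpent-3-en-1-yl]oxy}(tert-butyl)dimethylsilane | BrC/C=C(\C)CCO[Si](C)(C)C(C)(C)C | intermediate
13 | 2,2-dimethyl-1,3-dioxan-5-one | CC1(C)OCC(=O)CO1 | starting material
14 | (S)-1-amino-2-(methoxymethyl)pyrrolidine (SAMP) | COC[C@@H]1CCCN1N | starting material
15 | (2S)-N-(2,2-dimethyl-1,3-dioxan-5-ylidene)-2-(methoxymethyl)pyrrolidin-1-amine | COC[C@@H]1CCCN1N=C1COC(C)(C)OC1 | intermediate
16 | lithium azaenolate of 15 (deprotonated at C4 of the dioxane) | [Li+].COC[C@@H]1CCCN1[N-]C1=COC(C)(C)OC1 | intermediate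
17 | (2S)-N-[(4S)-4-{(2E)-5-[(tert-butyldimethylsilyl)oxy]-3-methylpent-2-en-1-yl}-2,2-dimethyl-1,3-dioxan-5-ylidene]-2-(methoxymethyl)pyrrolidin-1-amine (C=N geometry not fixed) | COC[C@@H]1CCCN1N=C1COC(C)(C)O[C@H]1C/C=C(\C)CCO[Si](C)(C)C(C)(C)C | intermediate
18 | (4S)-4-{(2E)-5-[(tert-butyldimethylsilyl)oxy]-3-methylpent-2-en-1-yl}-2,2-dimethyl-1,3-dioxan-5-one | O=C1COC(C)(C)O[C@H]1C/C=C(\C)CCO[Si](C)(C)C(C)(C)C | intermediate
19 | tert-butyl{[(3E)-5-[(4S)-2,2-dimethyl-5-methylidene-1,3-dioxan-4-yl]-3-methylpent-3-en-1-yl]oxy}dimethylsilane | C=C1COC(C)(C)O[C@H]1C/C=C(\C)CCO[Si](C)(C)C(C)(C)C | intermediate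
20 | tert-butyl(2-{(2R,3R)-3-[((4S)-2,2-dimethyl-5-methylidene-1,3-dioxan-4-yl)methyl]-2-methyloxiran-2-yl}ethoxy)dimethylsilane | C=C1COC(C)(C)O[C@H]1C[C@H]2O[C@]2(C)CCO[Si](C)(C)C(C)(C)C | intermediate
21 | 2-{(2R,3R)-3-[((4S)-2,2-dimethyl-5-methylidene-1,3-dioxan-4-yl)methyl]-2-methyloxiran-2-yl}ethan-1-ol | C=C1COC(C)(C)O[C@H]1C[C@H]2O[C@]2(C)CCO | intermediate
22 | 2-{(2R,3R)-3-[((4S)-2,2-dimethyl-5-methylidene-1,3-dioxan-4-yl)methyl]-2-methyloxiran-2-yl}acetaldehyde | C=C1COC(C)(C)O[C@H]1C[C@H]2O[C@]2(C)CC=O | intermediate
23 | bromo{[(5R)-5-ethenyl-2-oxo-2,5-dihydrofuran-3-yl]methyl}zinc | Br[Zn]CC1=C[C@@H](C=C)OC1=O | intermediate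
24 | (4R,5R)-4-[(1S)-2-{(2R,3R)-3-[((4S)-2,2-dimethyl-5-methylidene-1,3-dioxan-4-yl)methyl]-2-methyloxiran-2-yl}-1-hydroxyethyl]-5-ethenyl-3-methylideneoxolan-2-one | C=C1C(=O)O[C@H](C=C)[C@H]1[C@@H](O)C[C@@]2(C)O[C@@H]2C[C@@H]3OC(C)(C)OCC3=C | intermediate
25 | angelic acid, (2Z)-2-methylbut-2-enoic acid | C/C=C(/C)C(=O)O | starting material
26 | (1R)-2-{(2R,3R)-3-[((4S)-2,2-dimethyl-5-methylidene-1,3-dioxan-4-yl)methyl]-2-methyloxiran-2-yl}-1-[(2R,3R)-2-ethenyl-4-methylidene-5-oxooxolan-3-yl]ethyl (2Z)-2-methylbut-2-enoate | C=C1C(=O)O[C@H](C=C)[C@H]1[C@H](OC(=O)/C(C)=C\C)C[C@@]2(C)O[C@@H]2C[C@@H]3OC(C)(C)OCC3=C | intermediate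
27 | (1R,3S,4Z,6R,7R,8R,10R)-8-angeloyloxy-1,10-epoxy-3,15-(isopropylidenedioxy)germacra-4,11(13)-dien-12,6-olide | C=C1C(=O)O[C@@H]2/C=C3/COC(C)(C)O[C@H]3C[C@H]3O[C@]3(C)C[C@@H](OC(=O)/C(C)=C\C)[C@@H]12 | intermediate
28 | (1R,3S,4Z,6R,7R,8R,10R)-8-angeloyloxy-1,10-epoxy-3,15-dihydroxygermacra-4,11(13)-dien-12,6-olide (CNP0187917.1) | C=C1C(=O)O[C@@H]2/C=C(/CO)[C@@H](O)C[C@H]3O[C@]3(C)C[C@@H](OC(=O)/C(C)=C\C)[C@@H]12 | target

## Step count and least certain steps

Total step count: 16. Longest linear sequence: 11 steps (9 → 28 through steps 5, 6 and 8–16). Steps 1–4 (lactone fragment) and step 7 (hydrazone) are convergent branches.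

**Step 15 (key step).** The strained ten-membered ring may close more slowly than the C6 vinyl groups of two molecules meet, so that oligomers form and the catalyst decays before cyclisation. The hindered C4 methylene may also fail to engage at all. Fallback: the ring is closed one stage earlier on a substrate with a different conformational bias. Starting from 24, the same catalyst under the same dilution would give the macrocyclic 8-epi alcohol acetonide F1, whose free hydroxyl and opposite C8 configuration change the folding of the chain. Mitsunobu esterification of F1 with 25 on the ring, with inversion, returns to the route at 27.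

**Step 14.** Displacement at the hindered C8 carbinol may be slower than elimination of the alkoxyphosphonium ion, and the phosphine may isomerise the angelate towards the tiglate. Fallback: inversion and acylation are separated. Starting from 24, a Mitsunobu reaction with the smaller and more acidic formic acid gives the inverted formate F2. Brief methanolysis (KHCO3, MeOH, 0 °C) gives the 8β-alcohol F3. Yamaguchi esterification with 25 (2,4,6-trichlorobenzoyl chloride, Et3N, then 4-dimethylaminopyridine), which proceeds with retention and keeps the Z geometry, returns to the route at 26.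

**Step 13.** The β,γ-epoxy aldehyde 22 may undergo β-elimination or epoxide opening in the aqueous zinc medium before the C–C bond forms. Fallback: the epoxide is introduced after the coupling. Starting from 19, desilylation gives dienol F4 and Dess–Martin oxidation gives the β,γ-unsaturated aldehyde F5. The zinc Barbier reaction with 8 gives the alkene analogue F6 of the adduct, and Mitsunobu esterification with 25 gives the tetraene ester F7. Shi epoxidation of the only electron-rich alkene of F7, run at the lower pH of the borate-buffered protocol to spare the lactone, returns to the route at 26.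

**Step 16.** Acid may open the strained macrocyclic epoxide, through attack of the freed 3-hydroxyl at C10 or by solvolysis, as fast as it removes the acetonide. Fallback: the acetonide is removed before the ring exists. Starting from 26, the same pyridinium acid in methanol gives the open-chain diol F8, in which the epoxide is an ordinary acyclic one. Ring-closing metathesis of F8 with the same catalyst, where the free allylic hydroxyls are expected to help rather than hinder, gives 28 directly.

**Step 1.** The enantioselectivity of alkyne addition to the small, unsubstituted enal may be low, or the sense may be opposite to the one assumed. Fallback: the centre is set by resolution. Starting from 1 and 2, deprotonation of 1 with n-BuLi and addition to 2 (THF, −78 °C) gives the racemic alcohol F9. Kinetic resolution by asymmetric epoxidation (Ti(OiPr)4, D-(−)-diisopropyl tartrate, t-BuOOH, 4 Å molecular sieves, CH2Cl2, −20 °C) consumes the S enantiomer at its vinyl group and leaves 4.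

## Further compounds

F1 | step 15 | (1R,3S,4Z,6R,7R,8S,10R)-1,10-epoxy-8-hydroxy-3,15-(isopropylidenedioxy)germacra-4,11(13)-dien-12,6-olide | C=C1C(=O)O[C@@H]2/C=C3/COC(C)(C)O[C@H]3C[C@H]3O[C@]3(C)C[C@H](O)[C@@H]12
F2 | step 14 | (1R)-2-{(2R,3R)-3-[((4S)-2,2-dimethyl-5-methylidene-1,3-dioxan-4-yl)methyl]-2-methyloxiran-2-yl}-1-[(2R,3R)-2-ethenyl-4-methylidene-5-oxooxolan-3-yl]ethyl formate | C=C1C(=O)O[C@H](C=C)[C@H]1[C@H](OC=O)C[C@@]2(C)O[C@@H]2C[C@@H]3OC(C)(C)OCC3=C
F3 | step 14 | (4R,5R)-4-[(1R)-2-{(2R,3R)-3-[((4S)-2,2-dimethyl-5-methylidene-1,3-dioxan-4-yl)methyl]-2-methyloxiran-2-yl}-1-hydroxyethyl]-5-ethenyl-3-methylideneoxolan-2-one | C=C1C(=O)O[C@H](C=C)[C@H]1[C@H](O)C[C@@]2(C)O[C@@H]2C[C@@H]3OC(C)(C)OCC3=C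
F4 | step 13 | (3E)-5-[(4S)-2,2-dimethyl-5-methylidene-1,3-dioxan-4-yl]-3-methylpent-3-en-1-ol | C=C1COC(C)(C)O[C@H]1C/C=C(\C)CCO
F5 | step 13 | (3E)-5-[(4S)-2,2-dimethyl-5-methylidene-1,3-dioxan-4-yl]-3-methylpent-3-enal | C=C1COC(C)(C)O[C@H]1C/C=C(\C)CC=O
F6 | step 13 | (4R,5R)-4-{(1S,3E)-5-[(4S)-2,2-dimethyl-5-methylidene-1,3-dioxan-4-yl]-1-hydroxy-3-methylpent-3-en-1-yl}-5-ethenyl-3-methylideneoxolan-2-one | C=C1C(=O)O[C@H](C=C)[C@H]1[C@@H](O)C/C(C)=C/C[C@@H]2OC(C)(C)OCC2=C
F7 | step 13 | (1R,3E)-5-[(4S)-2,2-dimethyl-5-methylidene-1,3-dioxan-4-yl]-1-[(2R,3R)-2-ethenyl-4-methylidene-5-oxooxolan-3-yl]-3-methylpent-3-en-1-yl (2Z)-2-methylbut-2-enoate | C=C1C(=O)O[C@H](C=C)[C@H]1[C@H](OC(=O)/C(C)=C\C)C/C(C)=C/C[C@@H]2OC(C)(C)OCC2=C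
F8 | step 16 | (1R)-1-[(2R,3R)-2-ethenyl-4-methylidene-5-oxooxolan-3-yl]-2-{(2R,3R)-3-[(2S)-2-hydroxy-3-(hydroxymethyl)but-3-en-1-yl]-2-methyloxiran-2-yl}ethyl (2Z)-2-methylbut-2-enoate | C=C1C(=O)O[C@H](C=C)[C@H]1[C@H](OC(=O)/C(C)=C\C)C[C@@]2(C)O[C@@H]2C[C@H](O)C(=C)CO
F9 | step 1 | rac-6-[(tert-butyldimethylsilyl)oxy]hex-1-en-4-yn-3-ol | C=CC(O)C#CCO[Si](C)(C)C(C)(C)C
A1 | alternative 1 | cis-fused hydroazulene diol monomesylate (C6 tertiary alcohol, C1 mesylate cis to the C10 methyl group, C8 4-methoxybenzyl ether, 3,15-bis-silyl ether) | C[C@@]12C[C@@H](OCc3ccc(OC)cc3)C[C@]1(O)/C=C(/CO[Si](C)(C)C(C)(C)C)[C@@H](O[Si](C)(C)C(C)(C)C)C[C@H]2OS(C)(=O)=O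
A2 | alternative 1 | (4Z,1(10)E)-cyclodecadien-6-one with C8 4-methoxybenzyl ether and 3,15-bis-silyl ether | O=C1/C=C(/CO[Si](C)(C)C(C)(C)C)[C@@H](O[Si](C)(C)C(C)(C)C)C/C=C(\C)C[C@@H](OCc2ccc(OC)cc2)C1
A3 | alternative 2 | ten-membered (4Z,1(10)E)-diene with C6 hydroxyl, C7 ethynyl group, C8 angelate and 3,15-bis-silyl ether | C#C[C@H]1[C@H](O)/C=C(/CO[Si](C)(C)C(C)(C)C)[C@@H](O[Si](C)(C)C(C)(C)C)C/C=C(\C)C[C@H]1OC(=O)/C(C)=C\C
A4 | alternative 2 | (4Z,1(10)E)-germacradienolide 8-angelate 3,15-bis-silyl ether | C=C1C(=O)O[C@@H]2/C=C(/CO[Si](C)(C)C(C)(C)C)[C@@H](O[Si](C)(C)C(C)(C)C)C/C=C(\C)C[C@@H](OC(=O)/C(C)=C\C)[C@@H]12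
A5 | alternative 3 | open-chain lactone with C8 bromomethyl ketone and C10 methyl ketone (C1 triethylsilyl ether, 3,15-bis-silyl ether) | CC(=O)[C@@H](O[Si](CC)(CC)CC)C[C@H](O[Si](C)(C)C(C)(C)C)/C(CO[Si](C)(C)C(C)(C)C)=C\[C@H]1OC(=O)C[C@@H]1C(=O)CBr
A6 | alternative 3 | ten-membered 10-hydroxy-8-ketone fused to the saturated lactone | C1C(=O)O[C@@H]2/C=C(/CO[Si](C)(C)C(C)(C)C)[C@@H](O[Si](C)(C)C(C)(C)C)C[C@H](O[Si](CC)(CC)CC)[C@](C)(O)CC(=O)[C@@H]12
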